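The C10–O bond of the butenolide carries the whole plan: C10 holds the lactone oxygen and is allylic to C11, the alkene carbon shared by the five-membered lactone and the 14-membered carbocycle. A palladium-catalysed allylic C–H oxidation lets the C20 carboxylic acid attack C10 of a but-3-enyl terminus. In one operation this forms C10–O, sets C10 and closes a 15-membered macrolactone, whose C10 vinyl and C12 methylene groups then face each other across the ester for ring-closing metathesis. The precursor is an acyclic tris-triethylsilyl seco acid with the three tertiary carbinols (C1, C4, C8) and both E-alkenes in place, ending in a 2-methylene acid and a but-3-enyl group.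

Key step: step 18

Remark on numbering: C1 isopropyl carbinol, C2=C3, C4 methyl carbinol, C5, C6=C7, C8 methyl carbinol, C9, C10 lactone CH, C11=C12, C13, C14, C20 lactone carbonyl; the target is 1S,4R,8S,10R, and seco acid 26 and macrolactone 27 carry the same configurations.

Assumption: (R)- and (S)-2-methylglycidol, 4-methylpent-2-yn-1-ol and D-(−)-diisopropyl tartrate are purchased.

Step 1
Reactants: 1 (R)-2-methylglycidol; 2 allylmagnesium bromide
Product: 3 (2S)-2-methylhex-5-ene-1,2-diol
Conditions: allylMgBr (2.5 equiv), CuI (10 mol%), THF, −30 to 0 °C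
Reagents that add atoms: none
Why: Copper-catalysed Grignard opening of a 2,2-disubstituted epoxide by SN2 attack at the unsubstituted carbon; the C8 stereocentre comes unchanged from the glycidol because no bond to it is broken (the first equivalent of Grignard reagent only deprotonates the hydroxyl).

Step 2
Reactants: 3 (2S)-2-methylhex-5-ene-1,2-diol
Product: 4 (2S)-2-methyl-1,2-bis[(triethylsilyl)oxy]hex-5-ene
Conditions: TESOTf (2.5 equiv), 2,6-lutidine, CH2Cl2, −78 to 0 °C
Reagents that add atoms: triethylsilyl trifluoromethanesulfonate, CC[Si](CC)(CC)OS(=O)(=O)C(F)(F)F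
Why: Silylation with a silyl triflate and a hindered base covers the tertiary as well as the primary hydroxyl.

Step 3
Reactants: 4 (2S)-2-methyl-1,2-bis[(triethylsilyl)oxy]hex-5-ene
Product: 5 (2S)-2-methyl-2-[(triethylsilyl)oxy]hex-5-enal
Conditions: (COCl)2, DMSO, CH2Cl2, −78 to −40 °C; Et3N, −78 to 0 °C
Reagents that add atoms: none
Why: Swern oxidation run directly on the silyl ether, in which the activated sulfoxide cleaves and oxidises only the primary triethylsilyl ether while the tertiary one is inert; the α-carbon is quaternary and cannot epimerise.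

Step 4
Reactants: 5 (2S)-2-methyl-2-[(triethylsilyl)oxy]hex-5-enal
Product: 6 (1E,3S)-1-iodo-3-methyl-3-[(triethylsilyl)oxy]hepta-1,6-diene
Conditions: CrCl2 (6 equiv), CHI3 (2 equiv), THF–dioxane, 0 °C to rt
Reagents that add atoms: iodoform, IC(I)I
Why: Takai olefination, in which the geminal dichromium species from iodoform adds to the aldehyde and eliminates to the E-iodoalkene, the bulky α-quaternary centre reinforcing E selectivity.

Step 5
Reactants: 7 (S)-2-methylglycidol
Product: 8 triethyl{[(2R)-2-methyloxiran-2-yl]methoxy}silane (triethylsilyl ether of (S)-2-methylglycidol)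
Conditions: TESCl, imidazole, CH2Cl2, 0 °C
Reagents that add atoms: chlorotriethylsilane, CC[Si](Cl)(CC)CC
Why: Standard silylation of a primary alcohol that leaves the epoxide and the future C4 stereocentre untouched.

Step 6
Reactants: 6 (1E,3S)-1-iodo-3-methyl-3-[(triethylsilyl)oxy]hepta-1,6-diene; 8 triethyl{[(2R)-2-methyloxiran-2-yl]methoxy}silane
Product: 10 (2R,4E,6S)-2,6-dimethyl-1,6-bis[(triethylsilyl)oxy]deca-4,9-dien-2-ol, via alkenyllithium 9 (not isolated)
Conditions: t-BuLi (2.1 equiv), Et2O, −78 °C; then 8, BF3·OEt2, −78 °C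
Reagents that add atoms: none
Why: Iodine–lithium exchange with retention of alkene geometry, then BF3-assisted SN2 opening of the epoxide at its CH2 carbon by the alkenyllithium; this forms C5–C6, delivers the E-C6=C7 alkene directly and leaves the glycidol-derived C4 centre intact.

Step 7
Reactants: 10 (2R,4E,6S)-2,6-dimethyl-1,6-bis[(triethylsilyl)oxy]deca-4,9-dien-2-ol
Product: 11 (2R,4E,6S)-2,6-dimethyl-1,2,6-tris[(triethylsilyl)oxy]deca-4,9-diene
Conditions: TESOTf, 2,6-lutidine, CH2Cl2, −78 to 0 °C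
Reagents that add atoms: triethylsilyl trifluoromethanesulfonate, CC[Si](CC)(CC)OS(=O)(=O)C(F)(F)F
Why: Silyl triflate silylation of the hindered tertiary alcohol.

Step 8
Reactants: 11 (2R,4E,6S)-2,6-dimethyl-1,2,6-tris[(triethylsilyl)oxy]deca-4,9-diene
Product: 12 (2R,4E,6S)-2,6-dimethyl-2,6-bis[(triethylsilyl)oxy]deca-4,9-dienal
Conditions: (COCl)2, DMSO, CH2Cl2, −78 to −40 °C; Et3N, −78 to 0 °C
Reagents that add atoms: none
Why: Swern oxidation with selective oxidative cleavage of the single primary silyl ether, as in step 3; the two tertiary silyl ethers and both alkenes are spectators.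

Step 9
Reactants: 12 (2R,4E,6S)-2,6-dimethyl-2,6-bis[(triethylsilyl)oxy]deca-4,9-dienal
Product: 13 (3R,5E,7S)-3,7-dimethyl-3,7-bis[(triethylsilyl)oxy]undeca-5,10-dien-1-yne
Conditions: dimethyl (1-diazo-2-oxopropyl)phosphonate, K2CO3, MeOH, 0 °C to rt
Reagents that add atoms: dimethyl (1-diazo-2-oxopropyl)phosphonate, COP(=O)(OC)C(=[N+]=[N-])C(C)=O
Why: Ohira–Bestmann (Seyferth–Gilbert) homologation, in which the diazophosphonate anion adds to the non-enolisable aldehyde and the alkylidene carbene rearranges to the terminal alkyne (new carbon C2).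

Step 10
Reactants: 14 4-methylpent-2-yn-1-ol
Product: 16 (2Z)-3-iodo-4-methylpent-2-en-1-ol, via alkenylaluminate 15 (not isolated)
Conditions: NaAlH2(OCH2CH2OMe)2 (Red-Al), THF, 0 °C to rt; then I2, −78 °C
Reagents that add atoms: iodine, II
Why: Hydroxyl-directed trans-hydroalumination of a propargylic alcohol places aluminium on C3 in a chelate ring with the CH2O group, and iodinolysis with retention gives the Z-iodoalkene (isopropyl trans to CH2OH).

Step 11
Reactants: 13 (3R,5E,7S)-3,7-dimethyl-3,7-bis[(triethylsilyl)oxy]undeca-5,10-dien-1-yne; 16 (2Z)-3-iodo-4-methylpent-2-en-1-ol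
Product: 17 (2Z,6R,8E,10S)-6,10-dimethyl-3-(propan-2-yl)-6,10-bis[(triethylsilyl)oxy]tetradeca-2,8,13-trien-4-yn-1-ol
Conditions: PdCl2(PPh3)2 (3 mol%), CuI (6 mol%), i-Pr2NH, THF, rt
Reagents that add atoms: none
Why: Sonogashira coupling of a terminal alkyne with an alkenyl iodide, which retains the alkene geometry and tolerates the free hydroxyl, the silyl ethers and the unactivated alkenes.

Step 12
Reactants: 17 (2Z,6R,8E,10S)-6,10-dimethyl-3-(propan-2-yl)-6,10-bis[(triethylsilyl)oxy]tetradeca-2,8,13-trien-4-yn-1-ol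
Product: 18 [(2R,3S)-3-{(3R,5E,7S)-3,7-dimethyl-3,7-bis[(triethylsilyl)oxy]undeca-5,10-dien-1-yn-1-yl}-3-(propan-2-yl)oxiran-2-yl]methanol
Conditions: Ti(OiPr)4 (0.3 equiv), D-(−)-diisopropyl tartrate (0.36 equiv), t-BuOOH, 4 Å MS, CH2Cl2, −20 °C
Reagents that add atoms: tert-butyl hydroperoxide, CC(C)(C)OO
Why: Sharpless asymmetric epoxidation of a trisubstituted allylic alcohol, in which the titanium tartrate selects the alkene face regardless of the remote stereocentres; D-(−)-tartrate gives the epoxide whose quaternary carbon becomes 1S, and only the allylic alcohol alkene reacts.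

Step 13
Reactants: 18 [(2R,3S)-3-{(3R,5E,7S)-3,7-dimethyl-3,7-bis[(triethylsilyl)oxy]undeca-5,10-dien-1-yn-1-yl}-3-(propan-2-yl)oxiran-2-yl]methanol
Product: 20 (3S,4E,6R,8E,10S)-6,10-dimethyl-3-(propan-2-yl)-6,10-bis[(triethylsilyl)oxy]tetradeca-4,8,13-triene-1,3-diol, via yne-diol 19 (not isolated)
Conditions: NaAlH2(OCH2CH2OMe)2 (Red-Al, 5 equiv), THF, −20 °C, then rt; Rochelle salt work-up
Reagents that add atoms: none
Why: Red-Al opening of a 2,3-epoxy alcohol, in which the primary alkoxide delivers hydride to C14 so that the C1–O bond and configuration are untouched; the tertiary propargylic alkoxide so formed then directs trans-hydroalumination of the alkyne to the E-C2=C3 alkene.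

Step 14
Reactants: 20 (3S,4E,6R,8E,10S)-6,10-dimethyl-3-(propan-2-yl)-6,10-bis[(triethylsilyl)oxy]tetradeca-4,8,13-triene-1,3-diol
Product: 21 (3S,4E,6R,8E,10S)-1-iodo-6,10-dimethyl-3-(propan-2-yl)-6,10-bis[(triethylsilyl)oxy]tetradeca-4,8,13-trien-3-ol
Conditions: I2, PPh3, imidazole, THF–MeCN, 0 °C
Reagents that add atoms: iodine, II
Why: Appel-type iodination, which is selective for the primary alcohol over the hindered tertiary allylic alcohol.

Step 15
Reactants: 21 (3S,4E,6R,8E,10S)-1-iodo-6,10-dimethyl-3-(propan-2-yl)-6,10-bis[(triethylsilyl)oxy]tetradeca-4,8,13-trien-3-ol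
Product: 22 (3S,4E,6R,8E,10S)-1-iodo-6,10-dimethyl-3-(propan-2-yl)-3,6,10-tris[(triethylsilyl)oxy]tetradeca-4,8,13-triene
Conditions: TESOTf, 2,6-lutidine, CH2Cl2, −78 to −20 °C
Reagents that add atoms: triethylsilyl trifluoromethanesulfonate, CC[Si](CC)(CC)OS(=O)(=O)C(F)(F)F
Why: Silyl triflate silylation of the tertiary allylic alcohol, which also prevents oxetane formation in the next step.

Step 16
Reactants: 22 (3S,4E,6R,8E,10S)-1-iodo-6,10-dimethyl-3-(propan-2-yl)-3,6,10-tris[(triethylsilyl)oxy]tetradeca-4,8,13-triene; 23 triethyl phosphonoacetate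
Product: 24 ethyl (5S,6E,8R,10E,12S)-2-(diethoxyphosphoryl)-8,12-dimethyl-5-(propan-2-yl)-5,8,12-tris[(triethylsilyl)oxy]hexadeca-6,10,15-trienoate (both C2 epimers)
Conditions: 23 (3 equiv), NaH, THF–DMF, 0 to 50 °C
Reagents that add atoms: none
Why: SN2 alkylation of the sodium salt of a phosphonoacetate by an unhindered primary iodide; the new centre at C12 is stereorandom and is destroyed in step 17.

Step 17
Reactants: 24 ethyl (5S,6E,8R,10E,12S)-2-(diethoxyphosphoryl)-8,12-dimethyl-5-(propan-2-yl)-5,8,12-tris[(triethylsilyl)oxy]hexadeca-6,10,15-trienoate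
Product: 26 (5S,6E,8R,10E,12S)-8,12-dimethyl-2-methylidene-5-(propan-2-yl)-5,8,12-tris[(triethylsilyl)oxy]hexadeca-6,10,15-trienoic acid, via ethyl 2-methylene ester 25 (not isolated)
Conditions: K2CO3, 37% aq. HCHO, THF, 60 °C; then LiOH·H2O, THF–H2O, 40 °C; HCl to pH 4 at 0 °C
Reagents that add atoms: formaldehyde, C=O; lithium hydroxide, [Li+].[OH-]
Why: Horner–Wadsworth–Emmons methylenation with formaldehyde turns the 2-phosphono ester into the 2-methylene ester, and saponification of the unhindered ethyl ester gives the acid without touching the tertiary silyl ethers.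

Step 18
Reactants: 26 (5S,6E,8R,10E,12S)-8,12-dimethyl-2-methylidene-5-(propan-2-yl)-5,8,12-tris[(triethylsilyl)oxy]hexadeca-6,10,15-trienoic acid
Product: 27 (6S,7E,9R,11E,13S,15R)-15-ethenyl-9,13-dimethyl-3-methylidene-6-(propan-2-yl)-6,9,13-tris[(triethylsilyl)oxy]-1-oxacyclopentadeca-7,11-dien-2-one
Conditions: Pd(OAc)2/1,2-bis(phenylsulfinyl)ethane (20 mol%), 1,4-benzoquinone (2 equiv), CH2Cl2 (0.01 M), 45 °C, 72 h
Reagents that add atoms: none
Why: Divalent palladium bound to the bis-sulfoxide cleaves a C10–H bond of the but-3-enyl terminus to give a π-allyl palladium carboxylate, benzoquinone triggers inner-sphere C–O reductive elimination at the internal allyl terminus (branched product) and then returns zerovalent palladium to the divalent state. The closest known reaction type is the palladium/bis-sulfoxide allylic C–H oxidative macrolactonization of ω-alkenoic acids to 14- to 19-membered lactones. The ring closes by attack of the C20 carboxylate oxygen on C10 within the palladium chelate, a 15-membered closure in which the allyl unit stays exocyclic as the C10 vinyl group. No reagent sets C10: the two π-allyl faces interconvert, and the closure should prefer the transition state in which the macrocycle accommodates the methyl and silyloxy groups on quaternary C8 (1,3 to C10) and the two E-alkenes without transannular strain, so the 10R outcome rests on substrate control and remains to be tested. The step needs selectivity for the one monosubstituted alkene, which the substrate secures: the C2=C3 and C6=C7 alkenes are internal and flanked by silyloxy-bearing quaternary carbons, the 2-methylene alkene is 1,1-disubstituted and electron-poor, and all three tertiary hydroxyls are silylated so that neither etherification nor ionization competes. High dilution suppresses oligomeric esters.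

Step 19
Reactants: 27 (6S,7E,9R,11E,13S,15R)-15-ethenyl-9,13-dimethyl-3-methylidene-6-(propan-2-yl)-6,9,13-tris[(triethylsilyl)oxy]-1-oxacyclopentadeca-7,11-dien-2-one
Product: 28 (4S,5E,7R,9E,11S,13R)-7,11-dimethyl-4-(propan-2-yl)-4,7,11-tris[(triethylsilyl)oxy]-14-oxabicyclo[11.2.1]hexadeca-1(16),5,9-trien-15-one
Conditions: second-generation Grubbs catalyst (10 mol%), toluene (0.002 M), 80 °C, argon sparge
Reagents that add atoms: none
Why: Ring-closing metathesis of a 2-substituted acrylate onto an allylic vinyl group, in which the ruthenium alkylidene formed at the C11 vinyl group closes on the C12 methylene with loss of ethene; this transannular five-membered closure creates the butenolide and the 14-membered carbocycle together, with the silyl ethers shielding the two E-alkenes.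

Step 20
Reactants: 28 (4S,5E,7R,9E,11S,13R)-7,11-dimethyl-4-(propan-2-yl)-4,7,11-tris[(triethylsilyl)oxy]-14-oxabicyclo[11.2.1]hexadeca-1(16),5,9-trien-15-one
Product: 29 (4S,5E,7R,9E,11S,13R)-4,7,11-trihydroxy-7,11-dimethyl-4-(propan-2-yl)-14-oxabicyclo[11.2.1]hexadeca-1(16),5,9-trien-15-one (CHEBI:68873)
Conditions: HF·pyridine, pyridine, THF, 0 °C to rt
Reagents that add atoms: none
Why: Fluoride-mediated cleavage of the three tertiary triethylsilyl ethers under buffered, non-basic conditions that leave the butenolide (acidic C10–H) and the tertiary allylic alcohols intact.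

Compound list
1 | (R)-2-methylglycidol, [(2R)-2-methyloxiran-2-yl]methanol | C[C@@]1(CO)CO1 | starting material
2 | allylmagnesium bromide | C=CC[Mg]Br | starting material
3 | (2S)-2-methylhex-5-ene-1,2-diol | OC[C@@](C)(O)CCC=C | intermediate
4 | (2S)-2-methyl-1,2-bis[(triethylsilyl)oxy]hex-5-ene | CC[Si](CC)(CC)OC[C@@](C)(O[Si](CC)(CC)CC)CCC=C | intermediate
5 | (2S)-2-methyl-2-[(triethylsilyl)oxy]hex-5-enal | O=C[C@@](C)(O[Si](CC)(CC)CC)CCC=C | intermediate
6 | (1E,3S)-1-iodo-3-methyl-3-[(triethylsilyl)oxy]hepta-1,6-diene | I/C=C/[C@@](C)(O[Si](CC)(CC)CC)CCC=C | intermediate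
7 | (S)-2-methylglycidol, [(2S)-2-methyloxiran-2-yl]methanol | C[C@]1(CO)CO1 | starting material
8 | triethyl{[(2R)-2-methyloxiran-2-yl]methoxy}silane | CC[Si](CC)(CC)OC[C@@]1(C)CO1 | intermediate
9 | [(1E,3S)-3-methyl-3-[(triethylsilyl)oxy]hepta-1,6-dien-1-yl]lithium | [Li]/C=C/[C@@](C)(O[Si](CC)(CC)CC)CCC=C | intermediate
10 | (2R,4E,6S)-2,6-dimethyl-1,6-bis[(triethylsilyl)oxy]deca-4,9-dien-2-ol | CC[Si](CC)(CC)OC[C@](C)(O)C/C=C/[C@@](C)(O[Si](CC)(CC)CC)CCC=C | intermediate
11 | (2R,4E,6S)-2,6-dimethyl-1,2,6-tris[(triethylsilyl)oxy]deca-4,9-diene | CC[Si](CC)(CC)OC[C@](C)(O[Si](CC)(CC)CC)C/C=C/[C@@](C)(O[Si](CC)(CC)CC)CCC=C | intermediate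
12 | (2R,4E,6S)-2,6-dimethyl-2,6-bis[(triethylsilyl)oxy]deca-4,9-dienal | O=C[C@](C)(O[Si](CC)(CC)CC)C/C=C/[C@@](C)(O[Si](CC)(CC)CC)CCC=C | intermediate
13 | (3R,5E,7S)-3,7-dimethyl-3,7-bis[(triethylsilyl)oxy]undeca-5,10-dien-1-yne | C#C[C@](C)(O[Si](CC)(CC)CC)C/C=C/[C@@](C)(O[Si](CC)(CC)CC)CCC=C | intermediate
14 | 4-methylpent-2-yn-1-ol | CC(C)C#CCO | starting material
15 | sodium 2,2-bis(2-methoxyethoxy)-3-(propan-2-yl)-2,5-dihydro-1,2-oxaaluminol-2-uide (cyclic alkenylaluminate) | [Na+].CC(C)C1=CCO[Al-]1(OCCOC)OCCOC | intermediate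
16 | (2Z)-3-iodo-4-methylpent-2-en-1-ol | CC(C)/C(I)=C/CO | intermediate
17 | (2Z,6R,8E,10S)-6,10-dimethyl-3-(propan-2-yl)-6,10-bis[(triethylsilyl)oxy]tetradeca-2,8,13-trien-4-yn-1-ol | CC(C)/C(=C/CO)C#C[C@](C)(O[Si](CC)(CC)CC)C/C=C/[C@@](C)(O[Si](CC)(CC)CC)CCC=C | intermediate
18 | [(2R,3S)-3-{(3R,5E,7S)-3,7-dimethyl-3,7-bis[(triethylsilyl)oxy]undeca-5,10-dien-1-yn-1-yl}-3-(propan-2-yl)oxiran-2-yl]methanol | CC(C)[C@@]1(C#C[C@](C)(O[Si](CC)(CC)CC)C/C=C/[C@@](C)(O[Si](CC)(CC)CC)CCC=C)O[C@@H]1CO | intermediate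
19 | (3S,6R,8E,10S)-6,10-dimethyl-3-(propan-2-yl)-6,10-bis[(triethylsilyl)oxy]tetradeca-8,13-dien-4-yne-1,3-diol | CC(C)[C@](CCO)(O)C#C[C@](C)(O[Si](CC)(CC)CC)C/C=C/[C@@](C)(O[Si](CC)(CC)CC)CCC=C | intermediate
20 | (3S,4E,6R,8E,10S)-6,10-dimethyl-3-(propan-2-yl)-6,10-bis[(triethylsilyl)oxy]tetradeca-4,8,13-triene-1,3-diol | CC(C)[C@](CCO)(O)/C=C/[C@](C)(O[Si](CC)(CC)CC)C/C=C/[C@@](C)(O[Si](CC)(CC)CC)CCC=C | intermediate
21 | (3S,4E,6R,8E,10S)-1-iodo-6,10-dimethyl-3-(propan-2-yl)-6,10-bis[(triethylsilyl)oxy]tetradeca-4,8,13-trien-3-ol | CC(C)[C@](CCI)(O)/C=C/[C@](C)(O[Si](CC)(CC)CC)C/C=C/[C@@](C)(O[Si](CC)(CC)CC)CCC=C | intermediate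
22 | (3S,4E,6R,8E,10S)-1-iodo-6,10-dimethyl-3-(propan-2-yl)-3,6,10-tris[(triethylsilyl)oxy]tetradeca-4,8,13-triene | CC(C)[C@](CCI)(O[Si](CC)(CC)CC)/C=C/[C@](C)(O[Si](CC)(CC)CC)C/C=C/[C@@](C)(O[Si](CC)(CC)CC)CCC=C | intermediate
23 | triethyl phosphonoacetate | CCOC(=O)CP(=O)(OCC)OCC | starting material
24 | ethyl (5S,6E,8R,10E,12S)-2-(diethoxyphosphoryl)-8,12-dimethyl-5-(propan-2-yl)-5,8,12-tris[(triethylsilyl)oxy]hexadeca-6,10,15-trienoate (C2 epimers) | CC(C)[C@](CCC(C(=O)OCC)P(=O)(OCC)OCC)(O[Si](CC)(CC)CC)/C=C/[C@](C)(O[Si](CC)(CC)CC)C/C=C/[C@@](C)(O[Si](CC)(CC)CC)CCC=C | intermediate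
25 | ethyl (5S,6E,8R,10E,12S)-8,12-dimethyl-2-methylidene-5-(propan-2-yl)-5,8,12-tris[(triethylsilyl)oxy]hexadeca-6,10,15-trienoate | CC(C)[C@](CCC(=C)C(=O)OCC)(O[Si](CC)(CC)CC)/C=C/[C@](C)(O[Si](CC)(CC)CC)C/C=C/[C@@](C)(O[Si](CC)(CC)CC)CCC=C | intermediate
26 | (5S,6E,8R,10E,12S)-8,12-dimethyl-2-methylidene-5-(propan-2-yl)-5,8,12-tris[(triethylsilyl)oxy]hexadeca-6,10,15-trienoic acid (seco acid) | CC(C)[C@](CCC(=C)C(=O)O)(O[Si](CC)(CC)CC)/C=C/[C@](C)(O[Si](CC)(CC)CC)C/C=C/[C@@](C)(O[Si](CC)(CC)CC)CCC=C | intermediate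
27 | (6S,7E,9R,11E,13S,15R)-15-ethenyl-9,13-dimethyl-3-methylidene-6-(propan-2-yl)-6,9,13-tris[(triethylsilyl)oxy]-1-oxacyclopentadeca-7,11-dien-2-one (15-membered macrolactone) | CC(C)[C@]1(O[Si](CC)(CC)CC)/C=C/[C@](C)(O[Si](CC)(CC)CC)C/C=C/[C@@](C)(O[Si](CC)(CC)CC)C[C@H](C=C)OC(=O)C(=C)CC1 | intermediate
28 | (4S,5E,7R,9E,11S,13R)-7,11-dimethyl-4-(propan-2-yl)-4,7,11-tris[(triethylsilyl)oxy]-14-oxabicyclo[11.2.1]hexadeca-1(16),5,9-trien-15-one | CC(C)[C@]1(O[Si](CC)(CC)CC)/C=C/[C@](C)(O[Si](CC)(CC)CC)C/C=C/[C@@](C)(O[Si](CC)(CC)CC)C[C@@H]2C=C(CC1)C(=O)O2 | intermediate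
29 | (4S,5E,7R,9E,11S,13R)-4,7,11-trihydroxy-7,11-dimethyl-4-(propan-2-yl)-14-oxabicyclo[11.2.1]hexadeca-1(16),5,9-trien-15-one (CHEBI:68873) | CC(C)[C@]1(O)/C=C/[C@](C)(O)C/C=C/[C@@](C)(O)C[C@@H]2C=C(CC1)C(=O)O2 | target

Total step count: 20. Longest linear sequence: 18 (steps 1–4, 6–9, 11–20).

Steps most likely to fail

1. Step 18. The C–O bond-forming reductive elimination may show poor or reversed facial selectivity at C10, because only the macrocyclic transition state discriminates the two π-allyl faces. Fallback: the oxidation is run on 26 without regard to selectivity and the wrong epimer, the 15S macrolactone F1 (10S in skeleton numbering), is separated. It is opened with LiOH in THF–H2O to the 10S hydroxy acid F2. F2 is closed again by Mitsunobu macrolactonization (PPh3, diisopropyl azodicarboxylate, toluene, high dilution), an SN2 displacement that inverts C10. The fallback sets out from 26 and comes back to the route at 27, so material of either configuration at C10 converges on 27.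

2. Step 19. The ruthenium alkylidene formed at C11 may cyclise onto C7 of the C6=C7 alkene instead of the hindered, electron-poor C12 methylene; this would give a five-membered carbocycle (C7–C11) and open the macrocycle. Fallback: setting out from 27, the C6=C7 alkene, the most electron-rich and least hindered one, is masked by anti addition of bromine (pyridinium tribromide, 1 equiv, CH2Cl2, −78 °C) as the anti-6,7-dibromide F3. Ring-closing metathesis under the conditions of step 19 then can only join C11 and C12 and gives the dibromo butenolide F4. Zinc dust in THF–AcOH at 0 °C removes the two bromines by anti elimination, restores the E-alkene and comes back to the route at 28.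

3. Step 13. During the alkyne reduction the alkenylaluminium intermediate may expel the C4 silyloxy group, or hydride may add to the alkynyl epoxide in the SN2′ sense; both lead to allenes. Fallback: setting out from 18, the Red-Al treatment is stopped at −40 °C so that only the epoxide opens, and yne-diol 19 is isolated. The alkyne is then reduced without aluminium by ruthenium-catalysed trans-hydrosilylation ([Cp*Ru(MeCN)3]PF6, (EtO)3SiH, CH2Cl2, 0 °C) to the alkenylsilane F5 (silicon mainly on C3; the regiochemistry does not matter). Protodesilylation with AgF in THF–MeOH–H2O, which spares the silyl ethers, comes back to the route at 20.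

Further compounds
F1 | step 18 | (6S,7E,9R,11E,13S,15S)-15-ethenyl-9,13-dimethyl-3-methylidene-6-(propan-2-yl)-6,9,13-tris[(triethylsilyl)oxy]-1-oxacyclopentadeca-7,11-dien-2-one (15-epimer of 27; 10S in skeleton numbering) | CC(C)[C@]1(O[Si](CC)(CC)CC)/C=C/[C@](C)(O[Si](CC)(CC)CC)C/C=C/[C@@](C)(O[Si](CC)(CC)CC)C[C@@H](C=C)OC(=O)C(=C)CC1
F2 | step 18 | (5S,6E,8R,10E,12S,14S)-14-hydroxy-8,12-dimethyl-2-methylidene-5-(propan-2-yl)-5,8,12-tris[(triethylsilyl)oxy]hexadeca-6,10,15-trienoic acid | CC(C)[C@](CCC(=C)C(=O)O)(O[Si](CC)(CC)CC)/C=C/[C@](C)(O[Si](CC)(CC)CC)C/C=C/[C@@](C)(O[Si](CC)(CC)CC)C[C@H](O)C=C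
F3 | step 19 | anti-11,12-dibromide of 27 (ring numbering of 27; one of the two anti diastereomers, either serves) | CC(C)[C@]1(O[Si](CC)(CC)CC)/C=C/[C@](C)(O[Si](CC)(CC)CC)C[C@H](Br)[C@H](Br)[C@@](C)(O[Si](CC)(CC)CC)C[C@H](C=C)OC(=O)C(=C)CC1
F4 | step 19 | anti-9,10-dibromide of 28 (ring numbering of 28; same anti diastereomer as F3) | CC(C)[C@]1(O[Si](CC)(CC)CC)/C=C/[C@](C)(O[Si](CC)(CC)CC)C[C@H](Br)[C@H](Br)[C@@](C)(O[Si](CC)(CC)CC)C[C@@H]2C=C(CC1)C(=O)O2
F5 | step 13 | (3S,4Z,6R,8E,10S)-6,10-dimethyl-3-(propan-2-yl)-5-(triethoxysilyl)-6,10-bis[(triethylsilyl)oxy]tetradeca-4,8,13-triene-1,3-diol | CC(C)[C@](CCO)(O)/C=C(\[Si](OCC)(OCC)OCC)[C@](C)(O[Si](CC)(CC)CC)C/C=C/[C@@](C)(O[Si](CC)(CC)CC)CCC=C
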